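**Retrosynthetic overview**
1. Target 17 comes from 16 by cleaving the silyl ether on the hydroxymethyl group of the (Z)-2-(hydroxymethyl)but-2-enoate.
2. 16 comes from ketone 6, formaldehyde 13 and enal 12 in one catalytic asymmetric crossed aldol–Tishchenko reaction. It makes the bond between C-2 and the ester-bearing CH2 carbon, the ester C–O bond and the C-1–H bond, and sets C-1 and C-2.
3. Enabling feature: the 1,3-diol monoester chain O–C1(H)(ring A)–C2(H)–CH2–O–C(=O), with the free benzylic carbinol C-1 in a 1,3-relation to the acylated primary oxygen. With C-1 at the ketone level, C-2 is an enolate carbon for formaldehyde, and C-1 then accepts hydride from the hemiacetal on the new CH2–O through a six-membered transition state.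
4. 6 comes from β-keto ester 3 and 4-methoxycinnamyl carbonate 2 (Tsuji–Trost allylation, dealkoxycarbonylation). 12 comes from crotonaldehyde 7 (α-iodination, reduction, silylation, formylation).
5. No ring is formed in the route: ring A (3,4-dimethoxyphenyl) arrives with 3 and ring B (4-methoxyphenyl) with 1.

Key step: step 8

Assumption: the enantiomer of the binaphthoxide catalyst in step 8 is chosen so that (2R,3S)-16 is formed; the sense of induction is checked in a test run.

**Step 1**
Reactants: 1 (E)-3-(4-methoxyphenyl)prop-2-en-1-ol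
Product: 2 methyl (E)-3-(4-methoxyphenyl)prop-2-en-1-yl carbonate
Conditions: ClCO2Me, pyridine, CH2Cl2, 0 °C
Reagents that add atoms: methyl chloroformate, COC(=O)Cl
Why: Acylation of the primary allylic alcohol with a chloroformate (carbonate formation) under buffered conditions should give the leaving group for palladium without ionizing the electron-rich cinnamyl system; no stereocenter is formed.

**Step 2**
Reactants: 2 methyl (E)-3-(4-methoxyphenyl)prop-2-en-1-yl carbonate; 3 ethyl 3-(3,4-dimethoxyphenyl)-3-oxopropanoate
Product: 4 ethyl (E)-2-(3,4-dimethoxybenzoyl)-5-(4-methoxyphenyl)pent-4-enoate (racemic)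
Conditions: Pd(PPh3)4 (3 mol%), 3 (1.3 equiv), THF, rt
Reagents that add atoms: none
Why: Tsuji–Trost allylic alkylation: zerovalent palladium ionizes the carbonate with loss of CO2, the methoxide formed deprotonates the β-keto ester, and the soft enolate attacks the unsubstituted terminus of the aryl-substituted π-allyl complex to give the linear (E)-product; the new stereocenter is racemic and is erased in step 3.

**Step 3**
Reactants: 4 ethyl (E)-2-(3,4-dimethoxybenzoyl)-5-(4-methoxyphenyl)pent-4-enoate
Product: 6 (E)-1-(3,4-dimethoxyphenyl)-5-(4-methoxyphenyl)pent-4-en-1-one, via sodium β-keto carboxylate 5 (not isolated)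
Conditions: NaCl, H2O, DMSO, 140 °C
Reagents that add atoms: none
Why: Krapcho dealkoxycarbonylation: chloride dealkylates the ethyl ester and the β-keto carboxylate loses CO2, under neutral conditions that should spare the styrene and the aryl methyl ethers.

**Step 4**
Reactants: 7 (E)-but-2-enal
Product: 8 (Z)-2-iodobut-2-enal
Conditions: I2, K2CO3, DMAP (20 mol%), THF/H2O (1:1), rt
Reagents that add atoms: iodine, II
Why: α-Iodination of an enal by a Baylis–Hillman-type addition–iodination–elimination sequence (DMAP adds at C-3, the enolate is iodinated, DMAP leaves); iodine takes the place of the α-hydrogen and so stands cis to the methyl group.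

**Step 5**
Reactants: 8 (Z)-2-iodobut-2-enal
Product: 9 (Z)-2-iodobut-2-en-1-ol
Conditions: NaBH4, CeCl3·7H2O, MeOH, 0 °C
Reagents that add atoms: none
Why: Luche 1,2-reduction of the enal should leave the vinyl iodide and its geometry untouched.

**Step 6**
Reactants: 9 (Z)-2-iodobut-2-en-1-ol
Product: 10 tert-butyl{[(Z)-2-iodobut-2-en-1-yl]oxy}dimethylsilane
Conditions: TBSCl, imidazole, CH2Cl2, rt
Reagents that add atoms: tert-butyldimethylsilyl chloride, CC(C)(C)[Si](C)(C)Cl
Why: Silyl ether formation masks the hydroxyl that becomes the free hydroxymethyl group of the acid part.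

**Step 7**
Reactants: 10 tert-butyl{[(Z)-2-iodobut-2-en-1-yl]oxy}dimethylsilane
Product: 12 (Z)-2-{[(tert-butyldimethylsilyl)oxy]methyl}but-2-enal, via vinyllithium 11 (not isolated)
Conditions: t-BuLi (2.1 equiv), Et2O, −78 °C; then DMF, −78 °C; pH 7 buffer
Reagents that add atoms: N,N-dimethylformamide, CN(C)C=O
Why: Iodine–lithium exchange proceeds with retention of alkene geometry and the vinyllithium is formylated by DMF (Bouveault aldehyde synthesis), so the formyl group ends cis to the methyl group.

**Step 8**
Reactants: 6 (E)-1-(3,4-dimethoxyphenyl)-5-(4-methoxyphenyl)pent-4-en-1-one; 13 formaldehyde; 12 (Z)-2-{[(tert-butyldimethylsilyl)oxy]methyl}but-2-enal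
Product: 16 (2R,3S)-3-(3,4-dimethoxyphenyl)-3-hydroxy-2-[(2E)-3-(4-methoxyphenyl)prop-2-en-1-yl]propyl (2Z)-2-{[(tert-butyldimethylsilyl)oxy]methyl}but-2-enoate, via β-hydroxy ketone 14 (not isolated), via hemiacetal 15 (not isolated)
Conditions: LaLi3(1,1'-binaphthalene-2,2'-diolate)3 (10 mol%, whichever enantiomer leads to the 2R,3S ester), LiOTf (30 mol%), 6 (1.1 equiv), 13 (1.0 equiv, THF solution), THF, −20 °C; then 12 (2.5 equiv), −20 °C to rt
Reagents that add atoms: none
Why: Proposed new method: the lanthanum–lithium binaphthoxide enolizes 6, the enolate adds to formaldehyde (the only aldehyde present in the first stage) to give aldolate 14, whose C-2 epimers interconvert under the basic catalyst by enolization and retro-aldol/aldol, and after 12 is added the aldolate oxygen forms hemiacetal 15, which passes its carbinol hydrogen as hydride to the ketone carbon through a lanthanum-bridged six-membered chair, leaving the acyl group on the primary oxygen and C-1 as the free carbinol. The closest known reaction types are the direct catalytic asymmetric aldol–Tishchenko reaction of aryl alkyl ketones with a single aldehyde under this heterobimetallic catalyst and the Evans–Tishchenko reduction of β-hydroxy ketones by a second aldehyde; new is the crossed version with formaldehyde as the carbon electrophile and an enal as the hydride donor. No ring is closed. C-1 is controlled by C-2 through the chair, in which the cinnamyl group is equatorial and anti to the incoming hydride (this should give the syn relation of the C-1 hydroxyl and the C-2 side chain), and C-2 and the absolute sense are controlled by the binaphthoxide ligand in a dynamic kinetic resolution, since hydride transfer is irreversible and expected to be slower than epimerization of 14. The step needs formaldehyde as the only carbon electrophile and 12 as the only hydride donor: the former follows from the much higher electrophilicity of formaldehyde than of the α-branched enal, the latter from the staging, in which one equivalent of formaldehyde is bound in the strongly exergonic hydroxymethylation before 12 is added. What 6 offers for this is a single enolizable methylene (C-2) next to an aryl ketone (C-1) that serves first as the activating group for C–C bond formation and then as the hydride acceptor.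

**Step 9**
Reactants: 16 (2R,3S)-3-(3,4-dimethoxyphenyl)-3-hydroxy-2-[(2E)-3-(4-methoxyphenyl)prop-2-en-1-yl]propyl (2Z)-2-{[(tert-butyldimethylsilyl)oxy]methyl}but-2-enoate
Product: 17 (2R,3S)-3-(3,4-dimethoxyphenyl)-3-hydroxy-2-[(2E)-3-(4-methoxyphenyl)prop-2-en-1-yl]propyl (2Z)-2-(hydroxymethyl)but-2-enoate
Conditions: HF·pyridine, pyridine, THF, 0 °C
Reagents that add atoms: none
Why: Fluoride-induced cleavage of the primary silyl ether (driven by the Si–F bond) under pyridine-buffered conditions should neither ionize the electron-rich benzylic carbinol nor promote acyl migration or Z-to-E isomerization of the enoate; both stereocenters are untouched.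

**Compound list**
1 | (E)-3-(4-methoxyphenyl)prop-2-en-1-ol (4-methoxycinnamyl alcohol) | COc1ccc(/C=C/CO)cc1 | starting material
2 | methyl (E)-3-(4-methoxyphenyl)prop-2-en-1-yl carbonate | COC(=O)OC/C=C/c1ccc(OC)cc1 | intermediate
3 | ethyl 3-(3,4-dimethoxyphenyl)-3-oxopropanoate | CCOC(=O)CC(=O)c1ccc(OC)c(OC)c1 | starting material
4 | ethyl (E)-2-(3,4-dimethoxybenzoyl)-5-(4-methoxyphenyl)pent-4-enoate (racemic) | CCOC(=O)C(C/C=C/c1ccc(OC)cc1)C(=O)c1ccc(OC)c(OC)c1 | intermediate
5 | sodium (E)-2-(3,4-dimethoxybenzoyl)-5-(4-methoxyphenyl)pent-4-enoate (racemic, not isolated) | [Na+].[O-]C(=O)C(C/C=C/c1ccc(OC)cc1)C(=O)c1ccc(OC)c(OC)c1 | intermediate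
6 | (E)-1-(3,4-dimethoxyphenyl)-5-(4-methoxyphenyl)pent-4-en-1-one | COc1ccc(/C=C/CCC(=O)c2ccc(OC)c(OC)c2)cc1 | intermediate
7 | (E)-but-2-enal (crotonaldehyde) | C/C=C/C=O | starting material
8 | (Z)-2-iodobut-2-enal | C/C=C(\I)C=O | intermediate
9 | (Z)-2-iodobut-2-en-1-ol | C/C=C(\I)CO | intermediate
10 | tert-butyl{[(Z)-2-iodobut-2-en-1-yl]oxy}dimethylsilane | C/C=C(\I)CO[Si](C)(C)C(C)(C)C | intermediate
11 | {(E)-1-[(tert-butyldimethylsilyl)oxy]but-2-en-2-yl}lithium (not isolated) | C/C=C(\[Li])CO[Si](C)(C)C(C)(C)C | intermediate
12 | (Z)-2-{[(tert-butyldimethylsilyl)oxy]methyl}but-2-enal | C/C=C(/CO[Si](C)(C)C(C)(C)C)C=O | intermediate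
13 | formaldehyde (monomer, from cracking of commercial paraformaldehyde) | C=O | starting material
14 | (E)-1-(3,4-dimethoxyphenyl)-2-(hydroxymethyl)-5-(4-methoxyphenyl)pent-4-en-1-one (both C-2 epimers in equilibrium, as metal alkoxide, not isolated) | COc1ccc(/C=C/CC(CO)C(=O)c2ccc(OC)c(OC)c2)cc1 | intermediate
15 | (2R,4E)-2-({[(2Z)-2-{[(tert-butyldimethylsilyl)oxy]methyl}-1-hydroxybut-2-en-1-yl]oxy}methyl)-1-(3,4-dimethoxyphenyl)-5-(4-methoxyphenyl)pent-4-en-1-one (hemiacetal of (2R)-14 with 12, hemiacetal carbon undefined, not isolated) | C/C=C(/CO[Si](C)(C)C(C)(C)C)C(O)OC[C@@H](C/C=C/c1ccc(OC)cc1)C(=O)c1ccc(OC)c(OC)c1 | intermediate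
16 | (2R,3S)-3-(3,4-dimethoxyphenyl)-3-hydroxy-2-[(2E)-3-(4-methoxyphenyl)prop-2-en-1-yl]propyl (2Z)-2-{[(tert-butyldimethylsilyl)oxy]methyl}but-2-enoate | C/C=C(/CO[Si](C)(C)C(C)(C)C)C(=O)OC[C@@H](C/C=C/c1ccc(OC)cc1)[C@H](O)c1ccc(OC)c(OC)c1 | intermediate
17 | (2R,3S)-3-(3,4-dimethoxyphenyl)-3-hydroxy-2-[(2E)-3-(4-methoxyphenyl)prop-2-en-1-yl]propyl (2Z)-2-(hydroxymethyl)but-2-enoate | C/C=C(/CO)C(=O)OC[C@@H](C/C=C/c1ccc(OC)cc1)[C@H](O)c1ccc(OC)c(OC)c1 | target

**Summary**
Total step count: 9. Longest linear sequence: 6 steps (steps 4 to 9, from 7 to 17).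

**Steps most likely to fail**

Step 8 (proposed new method). Several processes may go wrong. The formaldehyde hemiacetal may donate hydride itself, or C-2 may be hydroxymethylated a second time in the first stage. The basic catalyst may enolize 12 vinylogously, with loss of its (Z)-geometry or self-condensation. Hydride transfer to the electron-rich aryl ketone may be sluggish. Epimerization of 14 may be too slow relative to hydride transfer, which would erode the enantiomeric purity. The fallback uses known chemistry, sets out from 6 and returns at 16. Enolization of 6 with LiN(SiMe3)2 and Me3SiCl (THF, −78 °C) should give the (Z)-trimethylsilyl enol ether F1. A catalytic asymmetric Mukaiyama hydroxymethylation of F1 forms the same bond and should give the isolated (R)-β-hydroxy ketone F2. Its conditions are aqueous formaldehyde, Sc(OTf)3 and chiral 6,6'-bis(1-hydroxy-2,2-dimethylpropyl)-2,2'-bipyridine in DME/H2O at −20 °C, with the ligand enantiomer that delivers the (2R)-product. An Evans–Tishchenko reduction of F2 with 12 and SmI2 (20 mol%) in THF at −10 °C then passes through hemiacetal 15 to 16, with C-1 set by the same chair-like hydride transfer.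

Step 7. The vinyllithium 11 may lose lithium silanolate by β-elimination, or silicon may shift from oxygen to carbon before the formylation; the enal may also isomerize under base on work-up. The fallback sets out from 10 and returns at 12 without an organolithium. A palladium-catalysed aminocarbonylation of 10 (PdCl2(PPh3)2, CO 1 atm, MeNHOMe·HCl, Et3N, DMF, 50 °C) should give, with retention of geometry, the Weinreb amide F3. Reduction of F3 with i-Bu2AlH (THF, −78 °C) should give 12.

Step 9. The acyl group may migrate from the primary to the benzylic oxygen, the enoate may isomerize from Z to E, or the benzylic carbinol may ionize during the fluoride treatment. The fallback sets out from 9 and returns at 17; it carries the hydroxyl as a triethylsilyl ether, which dilute acid cleaves without fluoride. Treatment of 9 with Et3SiCl and imidazole should give the triethylsilyl ether F4. t-BuLi and then DMF should give, by way of the vinyllithium F5, the enal F6. The conditions of step 8 with 6 and 13 should give, by way of 14 and the hemiacetal F7, the ester F8. AcOH/THF/H2O (3:1:1) at 0 °C should then release 17.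

**Further compounds**
F1 | step 8 | {[(1Z,4E)-1-(3,4-dimethoxyphenyl)-5-(4-methoxyphenyl)penta-1,4-dien-1-yl]oxy}trimethylsilane | C[Si](C)(C)O/C(=C\C/C=C/c1ccc(OC)cc1)c1ccc(OC)c(OC)c1
F2 | step 8 | (2R,4E)-1-(3,4-dimethoxyphenyl)-2-(hydroxymethyl)-5-(4-methoxyphenyl)pent-4-en-1-one | OC[C@@H](C/C=C/c1ccc(OC)cc1)C(=O)c1ccc(OC)c(OC)c1
F3 | step 7 | (Z)-2-{[(tert-butyldimethylsilyl)oxy]methyl}-N-methoxy-N-methylbut-2-enamide | C/C=C(/CO[Si](C)(C)C(C)(C)C)C(=O)N(C)OC
F4 | step 9 | triethyl{[(Z)-2-iodobut-2-en-1-yl]oxy}silane | C/C=C(\I)CO[Si](CC)(CC)CC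
F5 | step 9 | {(E)-1-[(triethylsilyl)oxy]but-2-en-2-yl}lithium | C/C=C(\[Li])CO[Si](CC)(CC)CC
F6 | step 9 | (Z)-2-{[(triethylsilyl)oxy]methyl}but-2-enal | C/C=C(/CO[Si](CC)(CC)CC)C=O
F7 | step 9 | (2R,4E)-2-({[(2Z)-1-hydroxy-2-{[(triethylsilyl)oxy]methyl}but-2-en-1-yl]oxy}methyl)-1-(3,4-dimethoxyphenyl)-5-(4-methoxyphenyl)pent-4-en-1-one | C/C=C(/CO[Si](CC)(CC)CC)C(O)OC[C@@H](C/C=C/c1ccc(OC)cc1)C(=O)c1ccc(OC)c(OC)c1
F8 | step 9 | (2R,3S)-3-(3,4-dimethoxyphenyl)-3-hydroxy-2-[(2E)-3-(4-methoxyphenyl)prop-2-en-1-yl]propyl (2Z)-2-{[(triethylsilyl)oxy]methyl}but-2-enoate | C/C=C(/CO[Si](CC)(CC)CC)C(=O)OC[C@@H](C/C=C/c1ccc(OC)cc1)[C@H](O)c1ccc(OC)c(OC)c1
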